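**Retrosynthetic overview**

1. The target is reached from dione 10 by removing the MOM group on O7, and 10 from phenol 9 by methylating O5.
2. Key disconnection: the bond between chromene C6 and the adjacent dione carbonyl. The chromen-5-ol (as its magnesium phenoxide) is joined to 4-methoxyphenylglyoxal at the carbinol level, and a second glyoxal molecule raises the adduct to the 1,2-dione in the same pot.
3. Ring order: both benzene rings are bought. The pyran ring is the only ring made; it closes in the key operation (alkenyl Grignard addition to aldehyde 2, o-quinone methide, oxa-6π closure) just before the C6–C(=O) bond forms.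
4. Enabling feature: C6, the carbon that carries the dione, is the only free position ortho to O5, because the other ortho position, C4a, is the pyran ring fusion; a metal on O5 can therefore deliver the electrophile only to C6. The pyran carbon C4 lies between C5–O and C8a–O, which are equivalent in the symmetric aldehyde 2, so ring closure has no regiochemical choice.
5. Aldehyde 2 comes from 2,4,6-trihydroxybenzaldehyde 1 by 4-O-selective MOM protection.

Key step: step 2

Remark: 4-methoxyphenylglyoxal 4 is sold as its monohydrate; it is taken as dried by azeotropic distillation with toluene just before use, which is not counted as a step. The target has no stereocentre.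

**Route**

Step 1
Reactants: 1 2,4,6-trihydroxybenzaldehyde
Product: 2 2,6-dihydroxy-4-(methoxymethoxy)benzaldehyde
Conditions: MOMCl (1.05 equiv), K2CO3 (1.1 equiv), acetone, 0 °C to rt
Reagents that add atoms: chloromethyl methyl ether, COCCl
Why: Williamson etherification; the 4-hydroxyl, para to the formyl group, is the most acidic and the only one not held in a hydrogen bond to the carbonyl, so one equivalent of carbonate should form and alkylate the 4-phenoxide, as in the 4-O-selective mono-alkylation of 2,4-dihydroxy- and 2,4,6-trihydroxyaryl carbonyl compounds.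

Step 2
Reactants: 2 2,6-dihydroxy-4-(methoxymethoxy)benzaldehyde; 3 (2-methylprop-1-en-1-yl)magnesium bromide; 4 4-methoxyphenylglyoxal
Product: 9 1-[5-hydroxy-7-(methoxymethoxy)-2,2-dimethyl-2H-chromen-6-yl]-2-(4-methoxyphenyl)ethane-1,2-dione, via carbinolate 5 (not isolated), via o-quinone methide 6 (not isolated), via chromen-5-olate 7 (not isolated), via ketol alkoxide 8 (not isolated)
Conditions: EtMgBr (2.0 equiv), THF, −78 °C; 3 (1.05 equiv), −78 to 0 °C; solvent switch to PhMe, 80 °C; 4 (3.0 equiv, anhydrous), PhMe, 0 to 50 °C; aq NH4Cl
Reagents that add atoms: none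
Why: Proposed new method: a magnesium phenoxide relay: EtMgBr gives the bis(bromomagnesium) phenoxide of 2, 1,2-addition of 3 to the chelated formyl group gives carbinolate 5, which on heating loses (BrMg)2O to the vinyl o-quinone methide 6 and closes to the chromen-5-olate 7; the O5–Mg centre of 7 then binds the formyl group of 4 and delivers it through a six-membered chelate to the ortho carbon C6 (ketol alkoxide 8), and a second molecule of 4 takes up the carbinol hydride in a Meerwein–Ponndorf–Verley/Oppenauer transfer, leaving the dione as the magnesium chelate of 9. The closest known reaction types are the formation of 2H-chromenes from halomagnesium 2-(1-hydroxyalk-2-enyl)phenolates, the ortho-specific hydroxyalkylation of halomagnesium phenoxides with aldehydes and glyoxylates, and the magnesium-mediated ortho-formylation of phenols with paraformaldehyde, in which a second aldehyde molecule oxidises the first adduct; what is new is their telescoping and the use of an arylglyoxal as both the C2 electrophile and the hydride acceptor. The pyran ring is closed by thermal oxa-6π electrocyclisation of 6 (O1–C2 bond), without a regiochemical choice because the two oxygens flanking the former formyl carbon are equivalent. No stereocentre is set: the carbinol centres of 5 and 8 are racemic and are erased by the elimination and the oxidation. The selectivity needed is C6 against C8 and attack at the formyl instead of the keto carbon of 4; the first is secured because C6 is the only unsubstituted position ortho to the magnesium-bearing O5 (C4a is the ring fusion) and toluene suppresses the untemplated para pathway, the second by the higher electrophilicity of the formyl group in the O,O-chelated glyoxal.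

Step 3
Reactants: 9 1-[5-hydroxy-7-(methoxymethoxy)-2,2-dimethyl-2H-chromen-6-yl]-2-(4-methoxyphenyl)ethane-1,2-dione
Product: 10 1-[5-methoxy-7-(methoxymethoxy)-2,2-dimethyl-2H-chromen-6-yl]-2-(4-methoxyphenyl)ethane-1,2-dione
Conditions: MeI (3 equiv), K2CO3 (2 equiv), DMF, rt to 40 °C
Reagents that add atoms: iodomethane, CI
Why: Williamson O-methylation (SN2) of the only free hydroxyl, O5; the MOM acetal and the chromene are inert to carbonate and the non-enolisable dione cannot be C-alkylated.

Step 4
Reactants: 10 1-[5-methoxy-7-(methoxymethoxy)-2,2-dimethyl-2H-chromen-6-yl]-2-(4-methoxyphenyl)ethane-1,2-dione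
Product: 11 1-(7-hydroxy-5-methoxy-2,2-dimethyl-2H-chromen-6-yl)-2-(4-methoxyphenyl)ethane-1,2-dione
Conditions: 2 M aq HCl, THF, 40 °C
Reagents that add atoms: none
Why: acid hydrolysis of the MOM acetal, which should be fast for an acetal ortho to a carbonyl, while the aryl methyl ethers and the 2,2-dimethyl-2H-chromene should tolerate dilute aqueous acid; water instead of methanol as co-solvent avoids ketal formation at the dione.

**Compound list**

1 | 2,4,6-trihydroxybenzaldehyde | O=Cc1c(O)cc(O)cc1O | starting material
2 | 2,6-dihydroxy-4-(methoxymethoxy)benzaldehyde | COCOc1cc(O)c(C=O)c(O)c1 | intermediate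
3 | (2-methylprop-1-en-1-yl)magnesium bromide | CC(C)=C[Mg]Br | starting material
4 | 4-methoxyphenylglyoxal, 2-(4-methoxyphenyl)-2-oxoacetaldehyde | COc1ccc(C(=O)C=O)cc1 | starting material
5 | tris(bromomagnesium) salt of 2-(1-hydroxy-3-methylbut-2-en-1-yl)-5-(methoxymethoxy)benzene-1,3-diol (racemic, not isolated) | COCOc1cc(O[Mg]Br)c(C(O[Mg]Br)C=C(C)C)c(O[Mg]Br)c1 | intermediate
6 | bromomagnesium salt of (2Z)-3-hydroxy-5-(methoxymethoxy)-2-(3-methylbut-2-en-1-ylidene)cyclohexa-3,5-dien-1-one, the vinyl o-quinone methide (not isolated) | CC(C)=C/C=C1\C(=O)C=C(OCOC)C=C1O[Mg]Br | intermediate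
7 | bromomagnesium 7-(methoxymethoxy)-2,2-dimethyl-2H-chromen-5-olate (not isolated) | COCOc1cc(O[Mg]Br)c2C=CC(C)(C)Oc2c1 | intermediate
8 | bromomagnesium alkoxide of 2-hydroxy-2-[5-hydroxy-7-(methoxymethoxy)-2,2-dimethyl-2H-chromen-6-yl]-1-(4-methoxyphenyl)ethan-1-one (racemic, not isolated) | COCOc1cc2OC(C)(C)C=Cc2c(O)c1C(O[Mg]Br)C(=O)c1ccc(OC)cc1 | intermediate
9 | 1-[5-hydroxy-7-(methoxymethoxy)-2,2-dimethyl-2H-chromen-6-yl]-2-(4-methoxyphenyl)ethane-1,2-dione | COCOc1cc2OC(C)(C)C=Cc2c(O)c1C(=O)C(=O)c1ccc(OC)cc1 | intermediate
10 | 1-[5-methoxy-7-(methoxymethoxy)-2,2-dimethyl-2H-chromen-6-yl]-2-(4-methoxyphenyl)ethane-1,2-dione | COCOc1cc2OC(C)(C)C=Cc2c(OC)c1C(=O)C(=O)c1ccc(OC)cc1 | intermediate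
11 | 1-(7-hydroxy-5-methoxy-2,2-dimethyl-2H-chromen-6-yl)-2-(4-methoxyphenyl)ethane-1,2-dione | COc1ccc(C(=O)C(=O)c2c(O)cc3c(c2OC)C=CC(C)(C)O3)cc1 | target

**Step count and risks**

Total step count: 4. Longest linear sequence: 4 steps (1 → 2 → 9 → 10 → 11).

Steps most likely to fail:

1. Step 2 (proposed new method). The relay may stall at the ketol stage if hydride transfer to the glyoxal is slower than base-induced self-consumption of the glyoxal (intramolecular Cannizzaro). Residual Grignard reagent may add to the o-quinone methide, or untemplated attack para to O5 (at C8) may compete. The fallback uses known chemistry stepwise and sets out from 2. Only the Grignard addition and thermal cyclisation are run, and after an aq NH4Cl quench 7-(methoxymethoxy)-2,2-dimethyl-2H-chromen-5-ol F1 is isolated. F1 is converted with EtMgBr (1.0 equiv) in toluene into its magnesium phenoxide and treated with 4 (1.1 equiv) at 0 °C (ortho-specific hydroxyalkylation) to give the ketol 2-hydroxy-2-[5-hydroxy-7-(methoxymethoxy)-2,2-dimethyl-2H-chromen-6-yl]-1-(4-methoxyphenyl)ethan-1-one F2. Oxidation of F2 with activated MnO2 in CH2Cl2 (benzoin-to-benzil oxidation) comes back to the route at 9.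

2. Step 1. Site selectivity may be lost through alkylation of an ortho hydroxyl or double alkylation. The fallback sets out from 1, which is alkylated twice (MOMCl 2.2 equiv, i-Pr2NEt, CH2Cl2) to 2-hydroxy-4,6-bis(methoxymethoxy)benzaldehyde F3, where the last hydroxyl is shielded by its hydrogen bond to the formyl group. The acetal ortho to the formyl group is then cleaved alone (cat. HCl, MeOH, 0 °C; carbonyl-assisted and expected to be faster than cleavage of the para acetal), which comes back to the route at 2.

3. Step 3. Alkylation of the chelated, doubly ortho-substituted phenoxide may be slow, leaving time for alkylation of the ring-closed hemiketal form or for base-induced rearrangement of the 1,2-dione. The fallback sets out from 9 and methylates under Mitsunobu conditions (MeOH, PPh3, DIAD, THF, rt), which activates methanol instead of relying on a free phenoxide and avoids carbonate. It makes no new compound (F0) and comes back to the route at 10.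

**Further compounds**

F1 | step 2 | 7-(methoxymethoxy)-2,2-dimethyl-2H-chromen-5-ol | COCOc1cc(O)c2C=CC(C)(C)Oc2c1
F2 | step 2 | 2-hydroxy-2-[5-hydroxy-7-(methoxymethoxy)-2,2-dimethyl-2H-chromen-6-yl]-1-(4-methoxyphenyl)ethan-1-one (racemic) | COCOc1cc2OC(C)(C)C=Cc2c(O)c1C(O)C(=O)c1ccc(OC)cc1
F3 | step 1 | 2-hydroxy-4,6-bis(methoxymethoxy)benzaldehyde | COCOc1cc(O)c(C=O)c(OCOC)c1
F0 | step 3 | none | none
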